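The leftover in the violet run gave me the split. Of 0.20 equiv of second substrate, cross product held 3.12% of the starting material on the mean of 6 readings. I counted the rest as second product.

| flask | starting material | partner | second substrate | remark | time |
|---|---|---|---|---|---|
| violet | 44 mM | 1.8 equiv | 0.20 equiv | run made earlier |  |
| red | 44 mM | 0.90 equiv | 0.20 equiv | run made earlier |  |
| amber | 44 mM | 1.4 equiv | 0.20 equiv | run made earlier |  |
| green | 88 mM | 1.8 equiv | 0.20 equiv | run made earlier |  |
| noon | 44 mM | 1.80 equiv | 0.200 equiv (fed, over 25 s) | all else is in the flask from the start; the feed brings no volume worth counting | 6.0 min |
| summer | 44 mM | 1.80 equiv | 0.200 equiv | everything together at the start | 6.0 min |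
| dusk | 44 mM (fed, over 4.0 min) | 1.80 equiv | 0.200 equiv | all else is in the flask from the start; the feed brings no volume worth counting | 6.0 min |
| spring | 44 mM | 1.80 equiv | 0.200 equiv (fed, over 4.0 min) | all else is in the flask from the start; the feed brings no volume worth counting | 6.0 min |

- violet (time / min: target / %, cross product / %): 0.500: 42.0, 3.1; 0.833: 43.4, 4.7; 1.33: 43.0, 3.8; 2.00: 41.6, 2.9; 4.00: 40.1, 2.2; 6.00: 38.1, 2.0
- red (time / min: target / %, cross product / %): 1.33: 24.0, 6.2; 2.50: 23.6, 6.5; 4.00: 23.7, 4.3; 5.00: 23.5, 6.3; 6.00: 24.2, 7.1; 8.00: 21.5, 4.7
- amber (time / min: target / %, cross product / %): 1.33: 37.3, 4.4; 2.50: 35.9, 3.4; 4.00: 33.5, 4.1; 5.00: 32.0, 4.5; 6.00: 32.7, 4.2; 8.00: 32.5, 3.8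
- green (time / min: target / %, cross product / %): 0.500: 56.2, 5.0; 1.00: 56.7, 4.3; 2.00: 53.9, 3.9; 4.00: 50.5, 3.6; 8.00: 44.4, 4.8

(standard deviation of a reading: 1 percentage point)

- percentages count the starting material that a species holds: one side product counts as two
- steps that have been proposed: starting material + partner <-> target; 2 partner -> homo dimer; second substrate + partner -> second product; starting material + target -> side product; starting material + second substrate -> cross product

- the best flask by share of target in target plus cross product; "all alike" if 1.5 percentage points covers them all (noon / summer / dusk / spring / all alike)
- share of target in target plus cross product at the end, noon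
- share of target in target plus cross product at the end, summer
- share of target in target plus cross product at the end, dusk
- share of target in target plus cross product at the end, spring

Second substrate can go two ways, so I wanted one number, the split factor s. This is the selectivity factor: the rate to cross product over the rate to second product at equal [starting material] and [partner]. Then:

cross product / second product = s · [starting material] / [partner]

The red run gave a second way, with a mean cross product of 5.85%. In the first round I held both concentrations at their charges:

violet: s = 0.332
red: s = 0.372

The two parted, and red cheated more. On my count, second product took a larger share of its partner in the red run than in violet. So I went round again, taking off half of what each step had used: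

violet: s = 0.322
red: s = 0.353

The scatter on violet's mean is worth more in s than this gap. I kept the mean of the two as the split factor, 0.337.

Summer has violet's recipe. The split gave it 3.16% of cross product. With violet's target reading of 38.1% at 6.00 min, I reckoned summer's share at 92.3%.

For dusk, violet already showed 3.1% of cross product at 0.500 min, so I took the second substrate's life as shorter than that. In that time the dusk feed brought 12.5% of the starting material. That gave my estimate of 0.469% of cross product and, with the same target reading, a share of 98.8%. I placed noon and spring beside summer.

The forecast named dusk, with 93% for noon, 92.5% for summer, 98.7% for dusk and 92.8% for spring. Its ground for dusk was that “second substrate burns on partner before starting material arrives”.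

The flasks gave dusk as best, with 92.9% for noon, 91.8% for summer, >99.9% for dusk and 93.0% for spring.

    starting material + partner ⇌ target (K = 16.0 M⁻¹, k = 0.857 M⁻¹ s⁻¹)
    2 partner → homo dimer (k = 0.00527 M⁻¹ s⁻¹)
    second substrate + partner → second product (k = 18.8 M⁻¹ s⁻¹)
    starting material + target → side product (k = 0.00506 M⁻¹ s⁻¹)
    starting material + second substrate → cross product (k = 6.98 M⁻¹ s⁻¹)

Dusk ended with 0.0127% of cross product, far under my estimate. Its share first moved 5 points going down at 0.409 equiv of partner. Second substrate's half-life by its step with partner alone, at the partner charged in summer and dusk alike, is 0.47 s, a mean life of 0.672 s. In that life the dusk feed brought 0.123 mM of starting material. The neighbouring flask was dusk with 26 mM of starting material, its equivalents held. There the life lengthens and the feed slows by the same factor, so the starting material brought in that life stays the same: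

dusk: cross product = 0.0105%
neighbour: cross product = 0.0178%

The neighbour ended with 0.0214% of cross product, more than dusk.

The runs are simulated with constants of no real substance, noise included.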